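All runs are calculated with constants of no real substance.

You cannot take more bis adduct from a flask than its coupling partner pays for: if each bis adduct costs two partners and each tris adduct three, Tuesday's 1.20 equiv caps bis adduct at 60.0 % of the substrate, and the partner is the limiting reagent there.

all flasks: substrate 20 mM

|  | coupling partner | remark | time |
|---|---|---|---|
| midnight | 1.4 equiv | run made earlier |  |
| winter | 2.3 equiv | run made earlier |  |
| noon | 4.4 equiv | run made earlier |  |
| Tuesday's | 1.20 equiv |  | 12 min |
| Thursday's | 3.00 equiv |  | 12 min |
| Sunday's | 4.00 equiv |  | 12 min |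

- midnight (time / min: bis adduct / %, tris adduct / %): 1.00: 20, 0; 2.00: 27, 3; 3.00: 36, 7; 6.00: 46, 8; 12.0: 54, 5
- winter (time / min: bis adduct / %, tris adduct / %): 1.00: 34, 4; 2.00: 42, 10; 3.00: 47, 13; 6.00: 52, 20; 12.0: 64, 19
- noon (time / min: bis adduct / %, tris adduct / %): 2.50: 45, 35; 5.00: 44, 51; 8.00: 41, 56; 10.0: 40, 57; 12.0: 41, 57

(readings scatter by 1.5 percentage points)



* bis adduct at the end, in percent of the substrate charged, for each flask in turn (Tuesday's, Thursday's, Sunday's)

Thursday's and Sunday's charges lie above two equivalents, and for those I reckon by another rule. On the noon plateau, tris adduct over bis adduct, per equivalent of partner still free, reads 0.743; call this the split. Where it holds, bis adduct is the adducts' total divided by one plus split times free partner.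

The number that must be known well differs by flask. For Tuesday's it is the cost of two: midnight reached 77.1 % of its cap, which I carry over as 46.3 %. For Sunday's it is the split: with the substrate converted and a fraction 0.5 of it tris adduct, 1.50 equivalents stay free and bis adduct is 47.3 %, while a split of 0.817 gives 44.9 %. For Thursday's it is the total, with a fraction 0.333 of the substrate as tris adduct: complete conversion gives 66.9 %, and winter's total of 83.0 % gives 47.5 %, a wider swing than Sunday's. Midway between the winter and noon totals, I commit to 55.3 %.

The forecast says 47 %, 58 % and 46 %, higher than mine for Thursday's, and warns: “These are rough estimates, since the assumed stoichiometry is inferred, not proven”.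

The flasks give 48.2 %, 59.3 % and 46.0 %, so the forecast stands as right within the tolerance.

    substrate + coupling partner → mono adduct (k = 0.440 L mol⁻¹ s⁻¹)
    coupling partner + mono adduct → bis adduct (k = 1.60 L mol⁻¹ s⁻¹)
    coupling partner + bis adduct ⇌ tris adduct (K = 39.0 L mol⁻¹, k = 0.120 L mol⁻¹ s⁻¹)
    substrate ⇌ dormant form (K = 1.40, k = 0.0230 s⁻¹)

At 12.0 min the split reads 0.759 in Sunday's flask and 0.774 in Thursday's, whose adducts total 94.2 % against the forecast's 92 %. In Tuesday's flask, substrate and dormant form relax towards each other by their own step alone with a half-life of 0.293 min, far shorter than the 5.79 min of the whole flask's slowest mode. At 12.0 min Tuesday's flask holds 24.9 % dormant form beside 17.5 % substrate.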